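**Plan** (lignan numbering: ring carbons 1–6, benzylic C7, methine C8, methyl C9; primes for the syringyl half)

- **Cuts:** the C3–OH of the catechol ring is traced back to OMe, which makes both rings the same syringyl unit and the molecule C2-symmetric. The methyls C9/C9′ are raised to ester carbons. The bonds aryl C1–C7 and aryl C1′–C7′ are then cut together.
- **Enabling feature:** with C9/C9′ as CO2Me, C7/C7′ are β-carbons and C8/C8′ α-carbons of two acrylate units joined through C8–C8′. The core C7–C8(C9)–C8′(C9′)–C7′ is therefore 2,3-dimethylenesuccinate. The two benzene rings differ by one O-methyl only, so a single arylboronic acid fills both ends.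
- **Forward:** no ring is formed. Two ready-made arenes are joined to the C6 core in one twofold conjugate arylation. Then follow ester → CH2OH → CH2OMs → CH3, debenzylation and one oxidative O-demethylation.
- **Stereochemistry:** C8 and C8′ both arise in the arylation step by ligand-controlled protonation of the two rhodium enolates. Mismatched events end in the separable meso diester. (2R,3R) in the diester corresponds to (8R,8′R) in the target, and no later step touches these centres.

Key step: step 5

Assumption: the face chosen in a rhodium enolate protonation depends on ligand, donor and substrate and cannot be predicted safely. "DIFLUORPHOS" below therefore stands for the ligand antipode that gives (2R,3R)-12, and a first check on the sense of induction is whether it turns dimethyl itaconate and phenylboronic acid into dimethyl (R)-2-benzylsuccinate under the same conditions.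

Step 1
Reactants: 1 4-bromo-2,6-dimethoxyphenol; 2 benzyl bromide
Product: 3 2-(benzyloxy)-5-bromo-1,3-dimethoxybenzene
Conditions: BnBr (1.1 equiv), K2CO3, DMF, rt
Reagents that add atoms: benzyl bromide (2), BrCc1ccccc1
Why: Williamson ether synthesis, in which the acidic 2,6-dimethoxyphenoxide is alkylated on oxygen by the benzylic bromide while the aryl bromide is inert to carbonate.

Step 2
Reactants: 3 2-(benzyloxy)-5-bromo-1,3-dimethoxybenzene
Product: 6 [4-(benzyloxy)-3,5-dimethoxyphenyl]boronic acid, via aryllithium 4 (not isolated), via lithium aryltriisopropoxyborate 5 (not isolated)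
Conditions: n-BuLi, THF, −78 °C; B(OiPr)3, −78 °C → rt; 1 M HCl
Reagents that add atoms: triisopropyl borate, CC(C)OB(OC(C)C)OC(C)C; water, O
Why: Bromine–lithium exchange followed by electrophilic borylation, where exchange at −78 °C outruns ortho- or benzylic lithiation, the borate ester traps the aryllithium and mild acid hydrolyses the ate complex without harming the benzyl ether.

Step 3
Reactants: 7 but-2-yne-1,4-diol
Product: 8 but-2-yne-1,4-diyl dimethyl biscarbonate
Conditions: ClCO2Me (2.4 equiv), pyridine, CH2Cl2, 0 °C → rt
Reagents that add atoms: methyl chloroformate, COC(=O)Cl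
Why: Standard O-acylation of a primary propargylic diol with a chloroformate, with pyridine taking up the hydrogen chloride.

Step 4
Reactants: 8 but-2-yne-1,4-diyl dimethyl biscarbonate
Product: 10 dimethyl 2,3-dimethylenesuccinate, via allenoate carbonate 9 (not isolated)
Conditions: Pd2(dba)3·CHCl3 (2.5 mol %), PPh3 (20 mol %), CO (10 bar), THF/MeOH 4:1, BHT (trace), 40 °C; short silica plug, kept cold in dilute solution, used the same day
Reagents that add atoms: carbon monoxide, [C-]#[O+]
Why: Palladium-catalysed decarboxylative carbonylation of propargylic carbonates, in which SN2′ ionisation gives an allenylpalladium methoxide that inserts CO to allenoate 9, whose remaining allenylmethyl carbonate ionises in the same way to a 1,3-dien-2-ylpalladium that is carbonylated to 10, the methoxide released with CO2 ending as the ester methoxy group.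

Step 5
Reactants: 10 dimethyl 2,3-dimethylenesuccinate; 6 [4-(benzyloxy)-3,5-dimethoxyphenyl]boronic acid (two equivalents incorporated, three used)
Product: 12 dimethyl (2R,3R)-2,3-bis[4-(benzyloxy)-3,5-dimethoxybenzyl]succinate, via mono-adduct 11 (not isolated)
Conditions: Rh(acac)(C2H4)2 (6 mol %), DIFLUORPHOS (6.6 mol %, antipode chosen for the 2R,3R configuration of 12), 6 (3 equiv), 2-methoxyphenol (2.5 equiv), degassed 1,4-dioxane, 50 °C, 10 added by syringe pump; aqueous work-up, meso isomer removed by chromatography or crystallisation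
Reagents that add atoms: none
Why: Proposed new method: transmetallation of 6 to the Rh(I)–diphosphine gives an aryl–rhodium that carbometallates one methylene terminus of 10 (each CH2= is β to its own ester only, because the diene is cross-conjugated), the oxa-π-allyl rhodium enolate is protonated at its α-carbon by 2-methoxyphenol inside the ligand pocket to give 11, and 11, a branched itaconate-type acrylate, passes through the same cycle once more to give 12. The closest known reaction type is the Hayashi–Miyaura-type rhodium-catalysed conjugate arylation of α-substituted acrylates, itaconates and dehydroamino esters with enantioselective protonation by phenols, imides or boric acid, and the new element is its twofold use on a 2,3-dimethylenesuccinate. No ring is closed. C8 and C8′ (C2 and C3 of 12) are each fixed by the enolate face that the diphosphine leaves open to the proton donor, so both are under catalyst control, and one wrong protonation leads to the meso diastereomer, whose removal should leave 12 enantiomerically purer than a single protonation event would allow. The step needs α- rather than γ-protonation of the first, vinylogous enolate and no drift of 11 to the tetrasubstituted alkene, which kinetic protonation at the rhodium-bearing carbon, base-free conditions and an excess of a weakly acidic donor are meant to secure. Slow addition keeps the stationary concentration of 10 low and so holds back [4+2] dimerisation, polymerisation, η4-binding of the diene to rhodium and Michael capture of the enolate by a second diene.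

Step 6
Reactants: 12 dimethyl (2R,3R)-2,3-bis[4-(benzyloxy)-3,5-dimethoxybenzyl]succinate
Product: 13 (2R,3R)-2,3-bis[4-(benzyloxy)-3,5-dimethoxybenzyl]butane-1,4-diol
Conditions: LiAlH4, THF, 0 °C → rt
Reagents that add atoms: none
Why: Ester reduction with LiAlH4, in which hydride addition is far faster than enolisation so that C2 and C3 keep their configuration, the ethers are inert, and the diol offers a second chance to remove traces of the meso isomer.

Step 7
Reactants: 13 (2R,3R)-2,3-bis[4-(benzyloxy)-3,5-dimethoxybenzyl]butane-1,4-diol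
Product: 14 (2R,3R)-2,3-bis[4-(benzyloxy)-3,5-dimethoxybenzyl]butane-1,4-diyl dimethanesulfonate
Conditions: MsCl (3 equiv), Et3N (4 equiv), CH2Cl2, −10 → 0 °C; used without storage
Reagents that add atoms: methanesulfonyl chloride, CS(=O)(=O)Cl
Why: Sulfonate ester formation through sulfene, which with excess reagent at low temperature caps both primary alcohols faster than a monomesylate can close to the tetrahydrofuran and does not involve the stereocentres.

Step 8
Reactants: 14 (2R,3R)-2,3-bis[4-(benzyloxy)-3,5-dimethoxybenzyl]butane-1,4-diyl dimethanesulfonate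
Product: 15 1,1′-[(2R,3R)-2,3-dimethylbutane-1,4-diyl]bis[4-(benzyloxy)-3,5-dimethoxybenzene]
Conditions: LiEt3BH (5 equiv), THF, 0 °C → rt
Reagents that add atoms: none
Why: SN2 hydride displacement of primary sulfonates by lithium triethylborohydride, which tolerates β-branching and turns both CH2OMs groups into the methyls C9/C9′ without touching C8/C8′ or the ethers.

Step 9
Reactants: 15 1,1′-[(2R,3R)-2,3-dimethylbutane-1,4-diyl]bis[4-(benzyloxy)-3,5-dimethoxybenzene]
Product: 16 4,4′-[(2R,3R)-2,3-dimethylbutane-1,4-diyl]bis(2,6-dimethoxyphenol)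
Conditions: H2 (1 atm), 10 % Pd/C, EtOAc/MeOH, rt
Reagents that add atoms: none
Why: Catalytic hydrogenolysis of benzyl aryl ethers, under which methyl ethers, arenes and the saturated chain stay unchanged.

Step 10
Reactants: 16 4,4′-[(2R,3R)-2,3-dimethylbutane-1,4-diyl]bis(2,6-dimethoxyphenol)
Product: 18 sauriol B (5-[(2R,3R)-4-(4-hydroxy-3,5-dimethoxyphenyl)-2,3-dimethylbutyl]-3-methoxybenzene-1,2-diol), via ortho-quinone 17 (not isolated)
Conditions: IBX (0.8 equiv), DMF, 0 °C → rt; then aq. Na2S2O4, rt; unreacted 16 recovered and resubmitted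
Reagents that add atoms: 2-iodoxybenzoic acid (IBX, delivers the new ring oxygen), O=C1OI(=O)(O)c2ccccc12
Why: IBX-mediated oxidative demethylation of a 2-methoxyphenol, in which the phenol binds to iodine(V), oxygen is passed to the ortho carbon bearing OMe, loss of methanol gives 17 and dithionite reduces it in the same flask to the catechol; C2 symmetry and free ring rotation make all four methoxy groups equivalent, so any first demethylation gives 18, and a deficit of oxidant limits attack on the second ring.

**Compound list**
1 | 4-bromo-2,6-dimethoxyphenol | COc1cc(Br)cc(OC)c1O | starting material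
2 | benzyl bromide | BrCc1ccccc1 | starting material
3 | 2-(benzyloxy)-5-bromo-1,3-dimethoxybenzene | COc1cc(Br)cc(OC)c1OCc1ccccc1 | intermediate
4 | [4-(benzyloxy)-3,5-dimethoxyphenyl]lithium | [Li]c1cc(OC)c(OCc2ccccc2)c(OC)c1 | intermediate
5 | lithium [4-(benzyloxy)-3,5-dimethoxyphenyl]tri(propan-2-yloxy)borate | [Li+].CC(C)O[B-](OC(C)C)(OC(C)C)c1cc(OC)c(OCc2ccccc2)c(OC)c1 | intermediate
6 | [4-(benzyloxy)-3,5-dimethoxyphenyl]boronic acid | COc1cc(B(O)O)cc(OC)c1OCc1ccccc1 | intermediate
7 | but-2-yne-1,4-diol | OCC#CCO | starting material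
8 | but-2-yne-1,4-diyl dimethyl biscarbonate | COC(=O)OCC#CCOC(=O)OC | intermediate
9 | methyl 2-{[(methoxycarbonyl)oxy]methyl}buta-2,3-dienoate | C=C=C(COC(=O)OC)C(=O)OC | intermediate
10 | dimethyl 2,3-dimethylenesuccinate | C=C(C(=O)OC)C(=C)C(=O)OC | intermediate
11 | dimethyl (2R)-2-[4-(benzyloxy)-3,5-dimethoxybenzyl]-3-methylidenebutanedioate | COC(=O)[C@H](Cc1cc(OC)c(OCc2ccccc2)c(OC)c1)C(=C)C(=O)OC | intermediate
12 | dimethyl (2R,3R)-2,3-bis[4-(benzyloxy)-3,5-dimethoxybenzyl]succinate | COC(=O)[C@H](Cc1cc(OC)c(OCc2ccccc2)c(OC)c1)[C@@H](Cc1cc(OC)c(OCc2ccccc2)c(OC)c1)C(=O)OC | intermediate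
13 | (2R,3R)-2,3-bis[4-(benzyloxy)-3,5-dimethoxybenzyl]butane-1,4-diol | OC[C@H](Cc1cc(OC)c(OCc2ccccc2)c(OC)c1)[C@@H](Cc1cc(OC)c(OCc2ccccc2)c(OC)c1)CO | intermediate
14 | (2R,3R)-2,3-bis[4-(benzyloxy)-3,5-dimethoxybenzyl]butane-1,4-diyl dimethanesulfonate | CS(=O)(=O)OC[C@H](Cc1cc(OC)c(OCc2ccccc2)c(OC)c1)[C@@H](Cc1cc(OC)c(OCc2ccccc2)c(OC)c1)COS(C)(=O)=O | intermediate
15 | 1,1′-[(2R,3R)-2,3-dimethylbutane-1,4-diyl]bis[4-(benzyloxy)-3,5-dimethoxybenzene] | C[C@H](Cc1cc(OC)c(OCc2ccccc2)c(OC)c1)[C@@H](Cc1cc(OC)c(OCc2ccccc2)c(OC)c1)C | intermediate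
16 | 4,4′-[(2R,3R)-2,3-dimethylbutane-1,4-diyl]bis(2,6-dimethoxyphenol) | C[C@H](Cc1cc(OC)c(O)c(OC)c1)[C@@H](Cc1cc(OC)c(O)c(OC)c1)C | intermediate
17 | 5-[(2R,3R)-4-(4-hydroxy-3,5-dimethoxyphenyl)-2,3-dimethylbutyl]-3-methoxycyclohexa-3,5-diene-1,2-dione | COC1=CC(C[C@@H](C)[C@H](C)Cc2cc(OC)c(O)c(OC)c2)=CC(=O)C1=O | intermediate
18 | sauriol B, 5-[(2R,3R)-4-(4-hydroxy-3,5-dimethoxyphenyl)-2,3-dimethylbutyl]-3-methoxybenzene-1,2-diol | COc1cc(C[C@@H](C)[C@H](C)Cc2cc(OC)c(O)c(OC)c2)cc(O)c1O | target

**Total step count:** 10.

**Longest linear sequence:** 8 steps, either 1 → 3 → 6 → 12 → 13 → 14 → 15 → 16 → 18 or, equally long, 7 → 8 → 10 → 12 → … → 18.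

**Steps most likely to fail**

1. **Step 5.**
   - **What may go wrong:** γ-protonation of the first vinylogous enolate or drift of the alkene into conjugation with both esters. The second arylation may be sluggish at the branched acrylate. The first centre may bias the second protonation towards the meso series. The diene may be lost by dimerisation or by tight binding to rhodium, and the electron-rich boronic acid may protodeboronate.
   - **Fallback:** known chemistry that forms the C8–C8′ bond under auxiliary control instead of the aryl–C7 bonds. It sets out from 6 and comes back to the route at 13.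
   - **Course:** achiral rhodium-catalysed 1,4-addition of 6 to methyl acrylate ([Rh(cod)OH]2, dioxane/H2O) gives methyl 3-[4-(benzyloxy)-3,5-dimethoxyphenyl]propanoate F1. LiOH gives 3-[4-(benzyloxy)-3,5-dimethoxyphenyl]propanoic acid F2. Pivaloyl chloride/Et3N gives 3-[4-(benzyloxy)-3,5-dimethoxyphenyl]propanoic pivalic anhydride F3, which acylates lithiated (S)-4-isopropyloxazolidin-2-one to (S)-3-{3-[4-(benzyloxy)-3,5-dimethoxyphenyl]propanoyl}-4-isopropyloxazolidin-2-one F4.
   - **Coupling and return:** oxidative enolate homocoupling (LDA, then TiCl4, THF, −78 °C) joins two units on the face remote from the isopropyl groups. This gives (4S,4′S)-3,3′-{(2R,3R)-2,3-bis[4-(benzyloxy)-3,5-dimethoxybenzyl]butanedioyl}bis(4-isopropyloxazolidin-2-one) F5. LiBH4 (THF/MeOH) then removes both auxiliaries reductively and delivers 13.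

2. **Step 10.**
   - **What may go wrong:** the oxidant is distributed statistically over the two identical rings, so the second ring is over-oxidised. The 4-alkyl-ortho-quinone may tautomerise to a para-quinone methide, which can cyclise onto the other electron-rich ring before the reductant arrives.
   - **Fallback:** the rings are told apart by a protecting group instead of by oxidant stoichiometry. It sets out from 15 and comes back at 18.
   - **Course:** hydrogenolysis of 15 is stopped after uptake of one equivalent of hydrogen and gives 4-{(2R,3R)-4-[4-(benzyloxy)-3,5-dimethoxyphenyl]-2,3-dimethylbutyl}-2,6-dimethoxyphenol F6. Recovered 15 is resubmitted, and 16 is re-benzylated as in step 1.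
   - **Oxidation and return:** IBX needs a free phenol, so it can be used in slight excess and the reaction run to completion. This gives 5-{(2R,3R)-4-[4-(benzyloxy)-3,5-dimethoxyphenyl]-2,3-dimethylbutyl}-3-methoxycyclohexa-3,5-diene-1,2-dione F7, reduced in the same flask by dithionite to 5-{(2R,3R)-4-[4-(benzyloxy)-3,5-dimethoxyphenyl]-2,3-dimethylbutyl}-3-methoxybenzene-1,2-diol F8. A final hydrogenolysis (H2, Pd/C) gives 18.

3. **Step 4.**
   - **What may go wrong:** the second ionisation may be incomplete, so that the reaction stalls at the allenoate. Methanol may add in conjugate fashion or a further carbonylation may take place on the very electrophilic product. The diene may dimerise or polymerise during isolation.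
   - **Fallback:** the diene skeleton is built first as a storable dimetallated butadiene, and the esters are installed last under methanol-free conditions. It sets out from 7 and comes back at 10.
   - **Course:** SOCl2/pyridine converts 7 into 1,4-dichlorobut-2-yne F9. Two successive SN2′ displacements with a trimethylstannylcopper reagent (Me3SnLi, CuBr·SMe2, THF, −78 °C) give 2,3-bis(trimethylstannyl)buta-1,3-diene F10. A twofold Stille-type coupling with methyl chloroformate (Pd(PPh3)4, toluene, 60 °C) releases 10 directly before step 5.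

**Further compounds**
F1 | step 5 | methyl 3-[4-(benzyloxy)-3,5-dimethoxyphenyl]propanoate | COC(=O)CCc1cc(OC)c(OCc2ccccc2)c(OC)c1
F2 | step 5 | 3-[4-(benzyloxy)-3,5-dimethoxyphenyl]propanoic acid | OC(=O)CCc1cc(OC)c(OCc2ccccc2)c(OC)c1
F3 | step 5 | 3-[4-(benzyloxy)-3,5-dimethoxyphenyl]propanoic pivalic anhydride | CC(C)(C)C(=O)OC(=O)CCc1cc(OC)c(OCc2ccccc2)c(OC)c1
F4 | step 5 | (S)-3-{3-[4-(benzyloxy)-3,5-dimethoxyphenyl]propanoyl}-4-isopropyloxazolidin-2-one | CC(C)[C@H]1COC(=O)N1C(=O)CCc1cc(OC)c(OCc2ccccc2)c(OC)c1
F5 | step 5 | (4S,4′S)-3,3′-{(2R,3R)-2,3-bis[4-(benzyloxy)-3,5-dimethoxybenzyl]butanedioyl}bis(4-isopropyloxazolidin-2-one) | CC(C)[C@H]1COC(=O)N1C(=O)[C@H](Cc1cc(OC)c(OCc2ccccc2)c(OC)c1)[C@@H](Cc1cc(OC)c(OCc2ccccc2)c(OC)c1)C(=O)N1C(=O)OC[C@@H]1C(C)C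
F6 | step 10 | 4-{(2R,3R)-4-[4-(benzyloxy)-3,5-dimethoxyphenyl]-2,3-dimethylbutyl}-2,6-dimethoxyphenol | COc1cc(C[C@@H](C)[C@H](C)Cc2cc(OC)c(OCc3ccccc3)c(OC)c2)cc(OC)c1O
F7 | step 10 | 5-{(2R,3R)-4-[4-(benzyloxy)-3,5-dimethoxyphenyl]-2,3-dimethylbutyl}-3-methoxycyclohexa-3,5-diene-1,2-dione | COC1=CC(C[C@@H](C)[C@H](C)Cc2cc(OC)c(OCc3ccccc3)c(OC)c2)=CC(=O)C1=O
F8 | step 10 | 5-{(2R,3R)-4-[4-(benzyloxy)-3,5-dimethoxyphenyl]-2,3-dimethylbutyl}-3-methoxybenzene-1,2-diol | COc1cc(C[C@@H](C)[C@H](C)Cc2cc(OC)c(OCc3ccccc3)c(OC)c2)cc(O)c1O
F9 | step 4 | 1,4-dichlorobut-2-yne | ClCC#CCCl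
F10 | step 4 | 2,3-bis(trimethylstannyl)buta-1,3-diene | C=C([Sn](C)(C)C)C(=C)[Sn](C)(C)C
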